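**Assumption:** the target has no stereocentre and its only C=C is endocyclic, so it is achiral and "single enantiomer" needs no stereocontrol.

## Retrosynthetic overview

1. Target 18 ⇐ bis-benzyl ether 17 by hydrogenolysis; the pyranone ring C is closed last, from acetal 15 under acid.
2. Acetal 15 ⇐ 2'-hydroxychalcone 14 by oxidative 1,2-aryl shift with Tl(NO3)3.
3. Chalcone 14 ⇐ Claisen–Schmidt aldol condensation of ring A methyl ketone 12 with ring B chroman aldehyde 10 (key C–C bond).
4. Aldehyde 10 ⇐ chromanol 7 by ortho-formylation and O-methylation; 7 ⇐ chromanone 3 ⇐ phloroglucinol 1 + 3-methylbut-2-enoic acid 2.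
5. Ring order: dimethyldihydropyran ring of the chroman first (step 1), isoflavone pyranone ring last (step 10).

## Route

Step 1
Reactants: 1 phloroglucinol; 2 3-methylbut-2-enoic acid
Product: 3 5,7-dihydroxy-2,2-dimethylchroman-4-one
Conditions: MeSO3H/P2O5 (10:1 w/w), 70 °C, 1 h; ice-water quench
Reagents that add atoms: none
Why: Friedel–Crafts acylation followed by intramolecular oxa-Michael closure gives one regioisomer because the three ring positions of the symmetric triol are equivalent.

Step 2
Reactants: 3 5,7-dihydroxy-2,2-dimethylchroman-4-one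
Product: 4 7-(benzyloxy)-5-hydroxy-2,2-dimethylchroman-4-one
Conditions: BnBr (1.05 equiv), K2CO3 (1.2 equiv), acetone, reflux, 6 h
Reagents that add atoms: benzyl bromide, BrCc1ccccc1
Why: Williamson etherification is selective for the free 7-OH because the 5-OH is hydrogen-bonded to the C4 carbonyl.

Step 3
Reactants: 4 7-(benzyloxy)-5-hydroxy-2,2-dimethylchroman-4-one
Product: 5 7-(benzyloxy)-2,2-dimethyl-4-oxochroman-5-yl ethyl carbonate
Conditions: ClCO2Et (1.3 equiv), Et3N (1.5 equiv), THF, 0 °C, 1 h
Reagents that add atoms: ethyl chloroformate, CCOC(=O)Cl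
Why: O-acylation of the only free phenol gives the ortho-acyl aryl carbonate that activates the C4 carbonyl for reductive removal.

Step 4
Reactants: 5 7-(benzyloxy)-2,2-dimethyl-4-oxochroman-5-yl ethyl carbonate
Product: 7 7-(benzyloxy)-2,2-dimethylchroman-5-ol, via ortho-quinone methide 6 (not isolated)
Conditions: NaBH4 (4 equiv), THF/H2O, 0 °C to rt, 3 h; 1 M HCl quench
Reagents that add atoms: none
Why: In this reductive deoxygenation of an ortho-hydroxyaryl ketone carbonate, hydride reduces the ketone, the carbonate shifts to the benzylic oxygen and is expelled to give quinone methide 6, which takes a second hydride at C4 while the benzyl ether is untouched.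

Step 5
Reactants: 7 7-(benzyloxy)-2,2-dimethylchroman-5-ol
Product: 9 7-(benzyloxy)-5-hydroxy-2,2-dimethylchroman-6-carbaldehyde, via hydroxymethylphenol 8 (not isolated)
Conditions: MgCl2 (anhydrous, 2 equiv), Et3N (4 equiv), (CH2O)n (6 equiv), MeCN, reflux, 6 h; 1 M HCl work-up
Reagents that add atoms: paraformaldehyde (reacts as formaldehyde), C=O
Why: Magnesium-mediated ortho-formylation delivers formaldehyde through the magnesium phenoxide chelate only to C6, the single free ortho position (C4a is substituted, C8 is para), and a second formaldehyde oxidises salicyl alcohol 8 by hydride transfer.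

Step 6
Reactants: 9 7-(benzyloxy)-5-hydroxy-2,2-dimethylchroman-6-carbaldehyde
Product: 10 7-(benzyloxy)-5-methoxy-2,2-dimethylchroman-6-carbaldehyde
Conditions: MeI (3 equiv), K2CO3 (2 equiv), DMF, 40 °C, 12 h
Reagents that add atoms: methyl iodide, CI
Why: Williamson O-methylation in a polar aprotic solvent overcomes the chelation of the phenol to the aldehyde, and no other acidic site is present.

Step 7
Reactants: 11 2',4'-dihydroxyacetophenone
Product: 12 4'-(benzyloxy)-2'-hydroxyacetophenone
Conditions: BnBr (1.05 equiv), K2CO3 (1.2 equiv), acetone, reflux, 8 h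
Reagents that add atoms: benzyl bromide, BrCc1ccccc1
Why: Williamson etherification is selective for the 4'-OH because the 2'-OH is hydrogen-bonded to the acetyl group.

Step 8
Reactants: 12 4'-(benzyloxy)-2'-hydroxyacetophenone; 10 7-(benzyloxy)-5-methoxy-2,2-dimethylchroman-6-carbaldehyde
Product: 14 (E)-1-[4-(benzyloxy)-2-hydroxyphenyl]-3-[7-(benzyloxy)-5-methoxy-2,2-dimethylchroman-6-yl]prop-2-en-1-one, via aldol adduct 13 (not isolated)
Conditions: KOH (50% aq., 10 equiv), EtOH, rt to 40 °C, 48–72 h; then 2 M HCl, 0 °C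
Reagents that add atoms: none
Why: In this Claisen–Schmidt (crossed aldol) condensation the enolate of the methyl ketone adds to the non-enolisable aldehyde and aldol 13 dehydrates by E1cB to the conjugated enone, whose E geometry is set thermodynamically.

Step 9
Reactants: 14 the (E)-2'-hydroxychalcone
Product: 15 1-[4-(benzyloxy)-2-hydroxyphenyl]-2-[7-(benzyloxy)-5-methoxy-2,2-dimethylchroman-6-yl]-3,3-dimethoxypropan-1-one (racemic)
Conditions: Tl(NO3)3·3H2O (1.2 equiv), MeOH/HC(OMe)3 (3:1), rt, 4–12 h; filter off TlNO3, wash with water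
Reagents that add atoms: methanol, CO
Why: Oxythallation of the enone by trivalent thallium and loss of TlNO3 trigger an oxidative 1,2-aryl migration of the electron-rich ring B to the alpha carbon, and the resulting oxocarbenium ion is trapped by methanol as the dimethyl acetal; the new stereocentre is racemic and is destroyed in step 10.

Step 10
Reactants: 15 the dimethyl acetal
Product: 17 7-(benzyloxy)-3-[7-(benzyloxy)-5-methoxy-2,2-dimethylchroman-6-yl]-4H-chromen-4-one, via 2-methoxyisoflavanone 16 (not isolated)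
Conditions: 10% aq. HCl, MeOH/THF, 60 °C, 3 h
Reagents that add atoms: none
Why: Acid-catalysed transacetalisation by the 2'-OH closes ring C to 2-methoxyisoflavanone 16, which eliminates methanol to the conjugated isoflavone, while the benzyl ethers and the chroman ether survive dilute acid.

Step 11
Reactants: 17 the bis-benzyl isoflavone
Product: 18 glycyrrhizaisoflavone C, 7-hydroxy-3-(7-hydroxy-5-methoxy-2,2-dimethylchroman-6-yl)-4H-chromen-4-one
Conditions: H2 (1 atm), Pd/C (10 wt% Pd), EtOAc/MeOH (1:1), rt, 2–4 h, stopped at full conversion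
Reagents that add atoms: none
Why: Catalytic hydrogenolysis cleaves both benzyl aryl ethers under neutral conditions that leave the methyl ether, the chroman and, with monitoring, the C2=C3 bond intact.

## Compound list

1 | phloroglucinol (benzene-1,3,5-triol) | Oc1cc(O)cc(O)c1 | starting material
2 | 3-methylbut-2-enoic acid | CC(C)=CC(=O)O | starting material
3 | 5,7-dihydroxy-2,2-dimethylchroman-4-one | CC1(C)CC(=O)c2c(O)cc(O)cc2O1 | intermediate
4 | 7-(benzyloxy)-5-hydroxy-2,2-dimethylchroman-4-one | CC1(C)CC(=O)c2c(O)cc(OCc3ccccc3)cc2O1 | intermediate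
5 | 7-(benzyloxy)-2,2-dimethyl-4-oxochroman-5-yl ethyl carbonate | CCOC(=O)Oc1cc(OCc2ccccc2)cc2OC(C)(C)CC(=O)c12 | intermediate
6 | ortho-quinone methide, 7-(benzyloxy)-2,2-dimethyl-2,3-dihydro-5H-chromen-5-one (C4=C4a, C6=C7, C8=C8a) | CC1(C)CC=C2C(=O)C=C(OCc3ccccc3)C=C2O1 | intermediate (not isolated)
7 | 7-(benzyloxy)-2,2-dimethylchroman-5-ol | CC1(C)CCc2c(O)cc(OCc3ccccc3)cc2O1 | intermediate
8 | 7-(benzyloxy)-6-(hydroxymethyl)-2,2-dimethylchroman-5-ol (formed as its magnesium salt) | CC1(C)CCc2c(O)c(CO)c(OCc3ccccc3)cc2O1 | intermediate (not isolated)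
9 | 7-(benzyloxy)-5-hydroxy-2,2-dimethylchroman-6-carbaldehyde | CC1(C)CCc2c(O)c(C=O)c(OCc3ccccc3)cc2O1 | intermediate
10 | 7-(benzyloxy)-5-methoxy-2,2-dimethylchroman-6-carbaldehyde | COc1c(C=O)c(OCc2ccccc2)cc2OC(C)(C)CCc12 | intermediate
11 | 2',4'-dihydroxyacetophenone | CC(=O)c1ccc(O)cc1O | starting material
12 | 4'-(benzyloxy)-2'-hydroxyacetophenone | CC(=O)c1ccc(OCc2ccccc2)cc1O | intermediate
13 | 1-[4-(benzyloxy)-2-hydroxyphenyl]-3-[7-(benzyloxy)-5-methoxy-2,2-dimethylchroman-6-yl]-3-hydroxypropan-1-one (racemic aldol adduct) | O=C(CC(O)c1c(OC)c2CCC(C)(C)Oc2cc1OCc1ccccc1)c1ccc(OCc2ccccc2)cc1O | intermediate (not isolated)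
14 | (E)-1-[4-(benzyloxy)-2-hydroxyphenyl]-3-[7-(benzyloxy)-5-methoxy-2,2-dimethylchroman-6-yl]prop-2-en-1-one | O=C(/C=C/c1c(OC)c2CCC(C)(C)Oc2cc1OCc1ccccc1)c1ccc(OCc2ccccc2)cc1O | intermediate
15 | 1-[4-(benzyloxy)-2-hydroxyphenyl]-2-[7-(benzyloxy)-5-methoxy-2,2-dimethylchroman-6-yl]-3,3-dimethoxypropan-1-one (racemic at C2) | COC(OC)C(C(=O)c1ccc(OCc2ccccc2)cc1O)c1c(OC)c2CCC(C)(C)Oc2cc1OCc1ccccc1 | intermediate
16 | 7-(benzyloxy)-3-[7-(benzyloxy)-5-methoxy-2,2-dimethylchroman-6-yl]-2-methoxychroman-4-one (racemic mixture of diastereomers) | COC1Oc2cc(OCc3ccccc3)ccc2C(=O)C1c1c(OC)c2CCC(C)(C)Oc2cc1OCc1ccccc1 | intermediate (not isolated)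
17 | 7-(benzyloxy)-3-[7-(benzyloxy)-5-methoxy-2,2-dimethylchroman-6-yl]-4H-chromen-4-one | COc1c(-c2coc3cc(OCc4ccccc4)ccc3c2=O)c(OCc2ccccc2)cc2OC(C)(C)CCc12 | intermediate
18 | glycyrrhizaisoflavone C, 7-hydroxy-3-(7-hydroxy-5-methoxy-2,2-dimethylchroman-6-yl)-4H-chromen-4-one (achiral) | COc1c2c(cc(O)c1-c1coc3cc(O)ccc3c1=O)OC(C)(C)CC2 | target

## Step count and risk

Total steps: 11. Longest linear sequence: 10 (steps 1–6, then 8–11); step 7 is a one-step side branch.

Three steps most likely to fail:

**Step 9 (oxidative rearrangement with Tl(NO3)3).** Ring B is di-ortho-substituted and very electron-rich, so ring oxidation, ring thallation or aurone formation could compete with the aryl shift. The fallback is the chalcone epoxide route and sets out from 14. The chelated phenol is protected with MOMCl/NaH in DMF to give the 2'-O-methoxymethyl chalcone F1. Weitz–Scheffer epoxidation (H2O2, NaOH, MeOH/THF, 0 °C to rt) gives the racemic trans-epoxy ketone F2. BF3·OEt2 in CH2Cl2 at 0 °C opens the epoxide at the benzylic carbon and induces a 1,2-acyl shift to the beta-keto aldehyde F3. Warming F3 in 10% HCl/MeOH at 60 °C removes the methoxymethyl group and cyclodehydrates to 17, where the route is rejoined.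

**Step 5 (ortho-formylation at the hindered C6 between OH and OBn).** Conversion may be low. The fallback sets out from 7 and separates hydroxymethylation from oxidation. PhB(OH)2, (CH2O)n and catalytic EtCO2H in refluxing toluene (Dean–Stark) give the ortho-specific cyclic phenylboronate F4. Exchange with propane-1,3-diol frees compound 8, which is isolated this time. MnO2 in CH2Cl2 oxidises the benzylic alcohol to 9, where the route is rejoined.

**Step 4 (reductive removal of the C4 carbonyl).** Carbonate hydrolysis back to 4 or incomplete reduction could occur. The fallback sets out from 4, bypassing 5. NaBH4 in MeOH/THF gives the racemic 7-(benzyloxy)-2,2-dimethylchroman-4,5-diol F5. Ionic hydrogenation with Et3SiH/CF3CO2H in CH2Cl2 at 0 °C (hydride capture of the stabilised benzylic cation) then gives 7, where the route is rejoined.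

## Further compounds

F1 | step 9 | (E)-1-[4-(benzyloxy)-2-(methoxymethoxy)phenyl]-3-[7-(benzyloxy)-5-methoxy-2,2-dimethylchroman-6-yl]prop-2-en-1-one | COCOc1cc(OCc2ccccc2)ccc1C(=O)/C=C/c1c(OC)c2CCC(C)(C)Oc2cc1OCc1ccccc1
F2 | step 9 | trans-[4-(benzyloxy)-2-(methoxymethoxy)phenyl]{3-[7-(benzyloxy)-5-methoxy-2,2-dimethylchroman-6-yl]oxiran-2-yl}methanone (racemic, one enantiomer drawn) | COCOc1cc(OCc2ccccc2)ccc1C(=O)[C@H]1O[C@@H]1c1c(OC)c2CCC(C)(C)Oc2cc1OCc1ccccc1
F3 | step 9 | 3-[4-(benzyloxy)-2-(methoxymethoxy)phenyl]-2-[7-(benzyloxy)-5-methoxy-2,2-dimethylchroman-6-yl]-3-oxopropanal (racemic, enolisable) | COCOc1cc(OCc2ccccc2)ccc1C(=O)C(C=O)c1c(OC)c2CCC(C)(C)Oc2cc1OCc1ccccc1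
F4 | step 5 | cyclic phenylboronate of 8 (2-phenyl-4H-1,3,2-dioxaborinine ring fused across O5 and the C6 CH2O of the 7-(benzyloxy)-2,2-dimethylchroman) | CC1(C)CCc2c3OB(c4ccccc4)OCc3c(OCc3ccccc3)cc2O1
F5 | step 4 | 7-(benzyloxy)-2,2-dimethylchroman-4,5-diol (racemic) | CC1(C)CC(O)c2c(O)cc(OCc3ccccc3)cc2O1
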